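**Retrosynthetic overview**
- Both ArCH2CH2Ar bridges are traced back to diarylalkynes, so one final hydrogenation saturates both bridges and removes the single benzyl ether.
- Key step: a one-flask, halogen-selective double Sonogashira coupling on a bromo/iodo diaryl ether linchpin (3-ethynylphenol at C–I at rt, then 3-ethynylanisole at C–Br on warming), in place of the usual Ullmann ether / double Wittig sequence.
- The linchpin comes from Chan–Lam O-arylation of 2-(benzyloxy)-5-bromophenol with (4-iodophenyl)boronic acid; that phenol comes from Baeyer–Villiger oxidation of 2-(benzyloxy)-5-bromobenzaldehyde.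
- No ring is formed: all four benzene rings are bought and joined in the order B, C (ether bond), D, A.

Assumption: the target has no stereocentre or other stereogenic element, so it is one achiral compound and no stereocontrol is needed; ring A = 3-methoxyphenyl, ring B = central phenol ring, ring C = para-phenylene, ring D = 3-hydroxyphenyl.

**Route**

Step 1
Reactants: 1 2-(benzyloxy)-5-bromobenzaldehyde
Product: 3 2-(benzyloxy)-5-bromophenol, via aryl formate 2 (not isolated)
Conditions: mCPBA (1.3 equiv), CH2Cl2, 0 °C to rt; aq NaHCO3 wash; then K2CO3 (0.1 equiv), MeOH, rt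
Reagents that add atoms: mCPBA (3-chloroperoxybenzoic acid), OOC(=O)c1cccc(Cl)c1
Why: Baeyer–Villiger (Dakin-type) oxidation, in which the electron-rich ortho-alkoxyaryl group migrates in preference to hydrogen to give the aryl formate, which base-catalysed methanolysis converts to the phenol without touching C–Br or the benzyl ether.

Step 2
Reactants: 3 2-(benzyloxy)-5-bromophenol; 4 (4-iodophenyl)boronic acid (2 equiv)
Product: 5 1-(benzyloxy)-4-bromo-2-(4-iodophenoxy)benzene
Conditions: Cu(OAc)2 (20 mol %), pyridine (3 equiv), 4 Å MS, CH2Cl2, O2 (balloon), rt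
Reagents that add atoms: none
Why: Chan–Lam–Evans oxidative O-arylation, in which the aryl group passes from boron to divalent copper and is reductively eliminated onto the phenoxide at room temperature, conditions under which aryl bromides and iodides are inert, so both halogen handles survive.

Step 3
Reactants: 5 1-(benzyloxy)-4-bromo-2-(4-iodophenoxy)benzene; 6 3-ethynylphenol (1.0 equiv); 7 1-ethynyl-3-methoxybenzene (1.5 equiv)
Product: 9 3-((4-(2-(benzyloxy)-5-((3-methoxyphenyl)ethynyl)phenoxy)phenyl)ethynyl)phenol, via bromo monoalkyne 8 (not isolated)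
Conditions: 5 + 6, PdCl2(PPh3)2 (3 mol %), CuI (5 mol %), i-Pr2NH/THF, rt, argon; then 7, PdCl2(PhCN)2 (3 mol %), [HP(t-Bu)3]BF4 (6 mol %), 50 °C, same flask
Reagents that add atoms: none
Why: Sequential Sonogashira couplings, selective because zerovalent palladium with PPh3 inserts into C–I at room temperature but not into the electron-rich C–Br, which is engaged only after 6 is consumed by the more active P(t-Bu)3 catalyst on warming; the free phenol is tolerated under amine base.

Step 4
Reactants: 9 3-((4-(2-(benzyloxy)-5-((3-methoxyphenyl)ethynyl)phenoxy)phenyl)ethynyl)phenol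
Product: 10 2-[4-(3-hydroxyphenethyl)phenoxy]-4-(3-methoxyphenethyl)phenol (target)
Conditions: H2 (1 atm), 10% Pd/C, EtOAc/MeOH, rt
Reagents that add atoms: none
Why: Heterogeneous catalytic hydrogenation saturates both diarylalkynes to CH2CH2 and hydrogenolyses the aryl benzyl ether in the same operation, while the aryl methyl ether, diaryl ether and arene rings are untouched; no stereocentre is created.

**Compound list**

1 | 2-(benzyloxy)-5-bromobenzaldehyde | O=Cc1cc(Br)ccc1OCc1ccccc1 | starting material
2 | 2-(benzyloxy)-5-bromophenyl formate | O=COc1cc(Br)ccc1OCc1ccccc1 | intermediate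
3 | 2-(benzyloxy)-5-bromophenol | Oc1cc(Br)ccc1OCc1ccccc1 | intermediate
4 | (4-iodophenyl)boronic acid | OB(O)c1ccc(I)cc1 | starting material
5 | 1-(benzyloxy)-4-bromo-2-(4-iodophenoxy)benzene | Brc1ccc(OCc2ccccc2)c(Oc2ccc(I)cc2)c1 | intermediate
6 | 3-ethynylphenol | Oc1cccc(C#C)c1 | starting material
7 | 1-ethynyl-3-methoxybenzene (3-ethynylanisole) | COc1cccc(C#C)c1 | starting material
8 | 3-((4-(2-(benzyloxy)-5-bromophenoxy)phenyl)ethynyl)phenol | Oc1cccc(C#Cc2ccc(Oc3cc(Br)ccc3OCc3ccccc3)cc2)c1 | intermediate
9 | 3-((4-(2-(benzyloxy)-5-((3-methoxyphenyl)ethynyl)phenoxy)phenyl)ethynyl)phenol | COc1cccc(C#Cc2ccc(OCc3ccccc3)c(Oc3ccc(C#Cc4cccc(O)c4)cc3)c2)c1 | intermediate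
10 | 2-[4-(3-hydroxyphenethyl)phenoxy]-4-(3-methoxyphenethyl)phenol | COc1cccc(CCc2ccc(O)c(Oc3ccc(CCc4cccc(O)c4)cc3)c2)c1 | target

**Totals and risks**

Total step count: 4. Longest linear sequence: 4 steps (1 → 3 → 5 → 9 → 10).

Steps most likely to fail, most risky first:

Step 3. The electron-rich bromide of 8 may couple slowly, and any 6 left from the first stage could end up on ring B. The fallback sets out from 5 and comes back to the route at 10. Only the room-temperature coupling of 5 with 6 is run and 8 is isolated. Commercial 3-vinylanisole is hydroborated with 9-BBN (THF, rt) to 9-[2-(3-methoxyphenyl)ethyl]-9-borabicyclo[3.3.1]nonane F1. F1 is joined to 8 by B-alkyl Suzuki–Miyaura coupling (PdCl2(dppf), aq K3PO4, THF/DMF, 60 °C) to give 3-((4-(2-(benzyloxy)-5-(3-methoxyphenethyl)phenoxy)phenyl)ethynyl)phenol F2. Hydrogenation of F2 under the step 4 conditions reduces the remaining alkyne, removes the benzyl group and gives 10.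

Step 2. The ortho-benzyloxy phenol is hindered, and homocoupling or protodeboronation of 4 may outrun O-arylation. The fallback sets out from 3 and comes back at 5. SNAr of 3 on 1-fluoro-4-nitrobenzene (K2CO3, DMF, 80 °C) gives 1-(benzyloxy)-4-bromo-2-(4-nitrophenoxy)benzene F3. Fe powder and NH4Cl (EtOH/H2O, 80 °C) reduce the nitro group, sparing C–Br and the benzyl ether, to 4-(2-(benzyloxy)-5-bromophenoxy)aniline F4. Diazotisation (NaNO2, aq HCl, MeCN, 0 °C) gives 4-(2-(benzyloxy)-5-bromophenoxy)benzenediazonium chloride F5, and KI converts it to 5 (Sandmeyer-type iodination).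

Step 4. Traces of iodide, phosphine or copper carried over from step 3 can poison Pd/C, so the reduction may stall at the stilbene or benzyl ether stage. The fallback sets out from 9 and comes back at 10, separating the two reductions without a metal surface. Diimide, generated from p-toluenesulfonyl hydrazide and NaOAc in refluxing DME/H2O, saturates both alkynes to give 3-(4-(2-(benzyloxy)-5-(3-methoxyphenethyl)phenoxy)phenethyl)phenol F6. BCl3 with pentamethylbenzene as cation scavenger (CH2Cl2, −78 °C) then cleaves the aryl benzyl ether selectively over the aryl methyl ether to give 10.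

**Further compounds**

F1 | step 3 | 9-[2-(3-methoxyphenyl)ethyl]-9-borabicyclo[3.3.1]nonane | COc1cccc(CCB2C3CCCC2CCC3)c1
F2 | step 3 | 3-((4-(2-(benzyloxy)-5-(3-methoxyphenethyl)phenoxy)phenyl)ethynyl)phenol | COc1cccc(CCc2ccc(OCc3ccccc3)c(Oc3ccc(C#Cc4cccc(O)c4)cc3)c2)c1
F3 | step 2 | 1-(benzyloxy)-4-bromo-2-(4-nitrophenoxy)benzene | [O-][N+](=O)c1ccc(Oc2cc(Br)ccc2OCc2ccccc2)cc1
F4 | step 2 | 4-(2-(benzyloxy)-5-bromophenoxy)aniline | Nc1ccc(Oc2cc(Br)ccc2OCc2ccccc2)cc1
F5 | step 2 | 4-(2-(benzyloxy)-5-bromophenoxy)benzenediazonium chloride | N#[N+]c1ccc(Oc2cc(Br)ccc2OCc2ccccc2)cc1.[Cl-]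
F6 | step 4 | 3-(4-(2-(benzyloxy)-5-(3-methoxyphenethyl)phenoxy)phenethyl)phenol | COc1cccc(CCc2ccc(OCc3ccccc3)c(Oc3ccc(CCc4cccc(O)c4)cc3)c2)c1
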